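**Plan**

- Feature: in ring C [C1(=O)–C2(coumarin-3-yl)=C3H–C4(=O)–C5(OH)(prenyl)–C6H2] the C2=C3 alkene is conjugated with the C4 ketone and C2 carries the coumarin. Cutting C2=C3 as an aldol condensation makes C2 the ketone of a 3-acylcoumarin and C3 the methyl of a C4 acetyl group; C5 is quaternary (one enolisable site) and C1 is held as a 1,3-dithiane (one acceptor carbonyl).
- Further cuts, in retrosynthetic order: C3'=C4' and the lactone C–O of the coumarin (Knoevenagel–lactonisation), C2–C3' (malonate half-ester), C1–C2 (dithiane anion + CO2), C6–C1 (dithiane anion + epoxide), the epoxide oxygen (Sharpless), then the chain bonds C4–C5 and C5–CH2.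
- Forward: the C3–C6 chain with its prenyl group is made as epoxy alcohol 7 in three steps; 1,3-dithiane joins C6 to C1 and then C1 to C2; the pyranone ring of the coumarin is built on β-keto ester 17; ring C is closed in step 11.
- Stereochemistry: C5 (R), the only stereocentre of the target, is set in step 3 by Sharpless kinetic resolution with L-(+)-DIPT, and its C–O bond is never broken afterwards. The C4 carbinol centre is temporary and is oxidised away in step 10.
- End game: oxidative removal of the C1 dithiane, then desilylation at C5.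

Key step: step 11

Remark: ring C atoms are numbered C1–C6 as in the first line, coumarin atoms carry primed locants, and the target SMILES is read as (R) at C5.

**Route**

Step 1
Reactants: 1 2,3-dibromoprop-1-ene; 2 (2-methylprop-1-en-1-yl)magnesium bromide
Product: 3 2-bromo-5-methylhexa-1,4-diene
Conditions: CuI (5 mol%), THF, −20 → 0 °C
Reagents that add atoms: none
Why: Copper-catalysed allylic substitution of the allylic bromide by the alkenyl Grignard reagent is a standard entry to 2-bromo-1,4-dienes, since the vinylic C–Br bond is inert and SN2 and SN2' attack give the same product.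

Step 2
Reactants: 3 2-bromo-5-methylhexa-1,4-diene; 4 acetaldehyde
Product: 6 rac-6-methyl-3-methylidenehept-5-en-2-ol, via vinyllithium 5 (not isolated)
Conditions: tBuLi (2.0 equiv), Et2O, −78 °C; MeCHO, −78 → 0 °C; H2O
Reagents that add atoms: none
Why: Bromine–lithium exchange of the 2-bromo-1-alkene followed by 1,2-addition of the vinyllithium to the aldehyde should give the secondary allylic alcohol, which may be racemic because the next step resolves it.

Step 3
Reactants: 6 rac-6-methyl-3-methylidenehept-5-en-2-ol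
Product: 7 (1S)-1-[(2R)-2-(3-methylbut-2-en-1-yl)oxiran-2-yl]ethan-1-ol
Conditions: Ti(OiPr)4 (0.1 equiv), L-(+)-DIPT (0.15 equiv), tBuOOH (0.45 equiv), 4 Å MS, CH2Cl2, −20 °C, stopped near 45% conversion
Reagents that add atoms: tert-butyl hydroperoxide, CC(C)(C)OO
Why: In a Sharpless kinetic resolution with L-(+)-DIPT the (S)-alcohol is epoxidised much faster than the (R)-alcohol and on the alkene face chosen by the tartrate, so the erythro epoxy alcohol should form with the future C5 in the required configuration, while the unreacted (R)-alcohol is removed by chromatography and the remote trisubstituted alkene, which is not allylic, is left alone.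

Step 4
Reactants: 7 (1S)-1-[(2R)-2-(3-methylbut-2-en-1-yl)oxiran-2-yl]ethan-1-ol; 8 1,3-dithiane
Product: 10 (2S,3R)-3-(1,3-dithian-2-ylmethyl)-6-methylhept-5-ene-2,3-diol, via 2-lithio-1,3-dithiane 9 (not isolated)
Conditions: 8 (1.6 equiv), nBuLi (1.5 equiv), THF, −30 °C; 7 pre-treated with nBuLi (1.0 equiv), THF, −78 °C; combined, DMPU, −30 °C → rt; H2O
Reagents that add atoms: none
Why: In this Corey–Seebach epoxide opening the lithiated dithiane attacks the unsubstituted epoxide CH2 of the lithium alkoxide of 7 by SN2, which forms the C6–C1 bond and leaves the C5–O bond and the C5 configuration untouched.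

Step 5
Reactants: 10 (2S,3R)-3-(1,3-dithian-2-ylmethyl)-6-methylhept-5-ene-2,3-diol
Product: 11 2-[(2R,3S)-2-(3-methylbut-2-en-1-yl)-2,3-bis(triethylsilyloxy)butyl]-1,3-dithiane
Conditions: Et3SiOSO2CF3 (2.6 equiv), 2,6-lutidine (4 equiv), CH2Cl2, −78 → 0 °C
Reagents that add atoms: triethylsilyl trifluoromethanesulfonate, CC[Si](CC)(CC)OS(=O)(=O)C(F)(F)F
Why: Silylation with the silyl triflate and 2,6-lutidine covers the secondary and the hindered tertiary hydroxyl alike and gives ethers that tolerate the organolithium and condensation steps ahead.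

Step 6
Reactants: 11 2-[(2R,3S)-2-(3-methylbut-2-en-1-yl)-2,3-bis(triethylsilyloxy)butyl]-1,3-dithiane; 12 carbon dioxide
Product: 14 2-[(2R,3S)-2-(3-methylbut-2-en-1-yl)-2,3-bis(triethylsilyloxy)butyl]-1,3-dithiane-2-carboxylic acid, via lithiated dithiane 13 (not isolated)
Conditions: tBuLi (1.2 equiv), THF–HMPA (10:1), −78 °C; CO2 (g), −78 → 0 °C; cold dilute HCl to pH 3
Reagents that add atoms: none
Why: Corey–Seebach umpolung by deprotonation of the 2-alkyl-1,3-dithiane in THF–HMPA, where a 1,4-related silyloxy group is known to stay on oxygen, and carboxylation of the carbanion should install C2 as a carboxylic acid.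

Step 7
Reactants: 14 2-[(2R,3S)-2-(3-methylbut-2-en-1-yl)-2,3-bis(triethylsilyloxy)butyl]-1,3-dithiane-2-carboxylic acid; 15 magnesium bis(3-ethoxy-3-oxopropanoate)
Product: 17 ethyl 3-{2-[(2R,3S)-2-(3-methylbut-2-en-1-yl)-2,3-bis(triethylsilyloxy)butyl]-1,3-dithian-2-yl}-3-oxopropanoate, via acyl imidazolide 16 (not isolated)
Conditions: CDI (1.2 equiv), THF, rt; 15 (1.0 equiv), rt → 45 °C; cold 0.5 M HCl
Reagents that add atoms: none
Why: In this Masamune homologation the acid is activated as its imidazolide, which C-acylates the magnesium malonate half-ester, and decarboxylation on acidification should give the β-keto ester under near-neutral conditions that spare the silyl ethers.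

Step 8
Reactants: 17 ethyl 3-{2-[(2R,3S)-2-(3-methylbut-2-en-1-yl)-2,3-bis(triethylsilyloxy)butyl]-1,3-dithian-2-yl}-3-oxopropanoate; 18 2-hydroxy-4-methoxybenzaldehyde
Product: 20 7-methoxy-3-({2-[(2R,3S)-2-(3-methylbut-2-en-1-yl)-2,3-bis(triethylsilyloxy)butyl]-1,3-dithian-2-yl}carbonyl)-2H-chromen-2-one, via benzylidene keto ester 19 (not isolated)
Conditions: piperidine (0.2 equiv), AcOH (0.2 equiv), 4 Å MS, toluene, 60 °C
Reagents that add atoms: none
Why: Knoevenagel condensation of the active methylene with the salicylaldehyde under piperidinium acetate catalysis, followed by lactonisation of the phenol onto the ethyl ester, is the standard synthesis of 3-acylcoumarins and places the methoxy group at C7'.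

Step 9
Reactants: 20 7-methoxy-3-({2-[(2R,3S)-2-(3-methylbut-2-en-1-yl)-2,3-bis(triethylsilyloxy)butyl]-1,3-dithian-2-yl}carbonyl)-2H-chromen-2-one
Product: 21 3-({2-[(2R,3S)-3-hydroxy-2-(3-methylbut-2-en-1-yl)-2-(triethylsilyloxy)butyl]-1,3-dithian-2-yl}carbonyl)-7-methoxy-2H-chromen-2-one
Conditions: PPTS (0.2 equiv), MeOH–CH2Cl2 (1:1), 0 °C
Reagents that add atoms: none
Why: Acid-catalysed methanolysis of silyl ethers is strongly slowed by steric hindrance, so the secondary triethylsilyl ether should be cleaved while the tertiary one on C5 stays.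

Step 10
Reactants: 21 3-({2-[(2R,3S)-3-hydroxy-2-(3-methylbut-2-en-1-yl)-2-(triethylsilyloxy)butyl]-1,3-dithian-2-yl}carbonyl)-7-methoxy-2H-chromen-2-one
Product: 22 7-methoxy-3-({2-[(2R)-2-(3-methylbut-2-en-1-yl)-3-oxo-2-(triethylsilyloxy)butyl]-1,3-dithian-2-yl}carbonyl)-2H-chromen-2-one
Conditions: (COCl)2, DMSO, CH2Cl2, −78 °C; Et3N, −78 → 0 °C
Reagents that add atoms: none
Why: Swern oxidation should convert the hindered secondary alcohol into the C4 methyl ketone without touching the dithiane, the alkene or the silyl ether, and it removes the temporary C4 stereocentre.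

Step 11
Reactants: 22 7-methoxy-3-({2-[(2R)-2-(3-methylbut-2-en-1-yl)-3-oxo-2-(triethylsilyloxy)butyl]-1,3-dithian-2-yl}carbonyl)-2H-chromen-2-one
Product: 25 7-methoxy-3-[(10R)-10-(3-methylbut-2-en-1-yl)-9-oxo-10-(triethylsilyloxy)-1,5-dithiaspiro[5.5]undec-7-en-7-yl]-2H-chromen-2-one, via lithium aldolate 23 (not isolated), via aldol trifluoroacetate 24 (not isolated)
Conditions: LiN(SiMe3)2 (1.1 equiv), THF, −78 → −40 °C; (CF3CO)2O (2.5 equiv), −78 °C; DBU (5 equiv), −78 °C → rt
Reagents that add atoms: none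
Why: LiN(SiMe3)2 removes a proton from the C3 methyl group, the only enolisable position of 22 because C5 is quaternary and the C2 ketone lies between the dithiane carbon C1 and coumarin C3'; the lithium enolate adds to the C2 carbonyl to give aldolate 23, which is trifluoroacetylated to 24 and then loses trifluoroacetate by E1cB elimination under DBU to form C2=C3. The closest known reaction is the aldol cyclodehydration of a 1,5-diketone that ends a Robinson annulation, here with a 3-acylcoumarin ketone as acceptor and the dehydration run through an ester in the same flask. Ring C closes in the 6-(enolexo)-exo-trig mode. No stereocentre is created in the product, since the C2 carbinol centre of 23 and 24 is lost on elimination and C5 has no acidic hydrogen. The step needs site selectivity in enolisation and carbonyl attack and chemoselectivity towards the coumarin: the C1 dithiane leaves C2 as the only acceptor carbonyl within reach and blocks β-elimination of the C5 oxygen, conjugate addition to C4' would need an eight-membered ring, and elimination can only run towards C3 because C1 and C3' carry no hydrogen. The bulky amide base at −78 °C and the absence of hydroxide or alkoxide should protect the lactone.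

Step 12
Reactants: 25 7-methoxy-3-[(10R)-10-(3-methylbut-2-en-1-yl)-9-oxo-10-(triethylsilyloxy)-1,5-dithiaspiro[5.5]undec-7-en-7-yl]-2H-chromen-2-one
Product: 26 7-methoxy-3-[(4R)-4-(3-methylbut-2-en-1-yl)-3,6-dioxo-4-(triethylsilyloxy)cyclohex-1-en-1-yl]-2H-chromen-2-one
Conditions: PhI(OCOCF3)2 (1.5 equiv), NaHCO3 (4 equiv), MeCN–H2O (9:1), 0 °C, 15 min
Reagents that add atoms: water, O
Why: Oxidative dithioketal cleavage with the hypervalent iodine reagent in buffered aqueous acetonitrile is fast at sulfur, is expected to spare the alkene, the lactone and the silyl ether, and leaves no free thiol that could add to the ene-dione.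

Step 13
Reactants: 26 7-methoxy-3-[(4R)-4-(3-methylbut-2-en-1-yl)-3,6-dioxo-4-(triethylsilyloxy)cyclohex-1-en-1-yl]-2H-chromen-2-one
Product: 27 3-[(4R)-4-hydroxy-4-(3-methylbut-2-en-1-yl)-3,6-dioxocyclohex-1-en-1-yl]-7-methoxy-2H-chromen-2-one (CNP0250763.1)
Conditions: HF·pyridine, pyridine, THF, 0 °C → rt
Reagents that add atoms: none
Why: Fluoride-mediated desilylation with pyridine-buffered HF is mildly acidic, so the tertiary β-hydroxy ketone should be released without the base-induced loss of water that would lead to the quinone.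

**Compound list**

1 | 2,3-dibromoprop-1-ene | C=C(Br)CBr | starting material
2 | (2-methylprop-1-en-1-yl)magnesium bromide | CC(C)=C[Mg]Br | starting material
3 | 2-bromo-5-methylhexa-1,4-diene | C=C(Br)CC=C(C)C | intermediate
4 | acetaldehyde | CC=O | starting material
5 | (5-methylhexa-1,4-dien-2-yl)lithium | [Li]C(=C)CC=C(C)C | intermediate (not isolated)
6 | rac-6-methyl-3-methylidenehept-5-en-2-ol | CC(O)C(=C)CC=C(C)C | intermediate
7 | (1S)-1-[(2R)-2-(3-methylbut-2-en-1-yl)oxiran-2-yl]ethan-1-ol | C[C@H](O)[C@@]1(CC=C(C)C)CO1 | intermediate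
8 | 1,3-dithiane | C1CSCSC1 | starting material
9 | 2-lithio-1,3-dithiane | [Li]C1SCCCS1 | intermediate (not isolated)
10 | (2S,3R)-3-(1,3-dithian-2-ylmethyl)-6-methylhept-5-ene-2,3-diol | C[C@H](O)[C@@](O)(CC=C(C)C)CC1SCCCS1 | intermediate
11 | 2-[(2R,3S)-2-(3-methylbut-2-en-1-yl)-2,3-bis(triethylsilyloxy)butyl]-1,3-dithiane | C[C@H](O[Si](CC)(CC)CC)[C@@](O[Si](CC)(CC)CC)(CC=C(C)C)CC1SCCCS1 | intermediate
12 | carbon dioxide | O=C=O | starting material
13 | 2-lithio derivative of 11 | C[C@H](O[Si](CC)(CC)CC)[C@@](O[Si](CC)(CC)CC)(CC=C(C)C)CC1([Li])SCCCS1 | intermediate (not isolated)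
14 | 2-[(2R,3S)-2-(3-methylbut-2-en-1-yl)-2,3-bis(triethylsilyloxy)butyl]-1,3-dithiane-2-carboxylic acid | C[C@H](O[Si](CC)(CC)CC)[C@@](O[Si](CC)(CC)CC)(CC=C(C)C)CC1(SCCCS1)C(=O)O | intermediate
15 | magnesium bis(3-ethoxy-3-oxopropanoate) (magnesium monoethyl malonate) | CCOC(=O)CC(=O)[O-].CCOC(=O)CC(=O)[O-].[Mg+2] | starting material
16 | N-acylimidazole of acid 14 | C[C@H](O[Si](CC)(CC)CC)[C@@](O[Si](CC)(CC)CC)(CC=C(C)C)CC1(SCCCS1)C(=O)n1ccnc1 | intermediate (not isolated)
17 | ethyl 3-{2-[(2R,3S)-2-(3-methylbut-2-en-1-yl)-2,3-bis(triethylsilyloxy)butyl]-1,3-dithian-2-yl}-3-oxopropanoate | C[C@H](O[Si](CC)(CC)CC)[C@@](O[Si](CC)(CC)CC)(CC=C(C)C)CC1(SCCCS1)C(=O)CC(=O)OCC | intermediate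
18 | 2-hydroxy-4-methoxybenzaldehyde | COc1ccc(C=O)c(O)c1 | starting material
19 | ethyl 2-[(2-hydroxy-4-methoxyphenyl)methylidene]-3-oxopropanoate bearing the dithianyl side chain of 17 at C3 (alkene geometry not fixed) | C[C@H](O[Si](CC)(CC)CC)[C@@](O[Si](CC)(CC)CC)(CC=C(C)C)CC1(SCCCS1)C(=O)C(=Cc1ccc(OC)cc1O)C(=O)OCC | intermediate (not isolated)
20 | 7-methoxy-3-({2-[(2R,3S)-2-(3-methylbut-2-en-1-yl)-2,3-bis(triethylsilyloxy)butyl]-1,3-dithian-2-yl}carbonyl)-2H-chromen-2-one | C[C@H](O[Si](CC)(CC)CC)[C@@](O[Si](CC)(CC)CC)(CC=C(C)C)CC1(SCCCS1)C(=O)c1cc2ccc(OC)cc2oc1=O | intermediate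
21 | 3-({2-[(2R,3S)-3-hydroxy-2-(3-methylbut-2-en-1-yl)-2-(triethylsilyloxy)butyl]-1,3-dithian-2-yl}carbonyl)-7-methoxy-2H-chromen-2-one | C[C@H](O)[C@@](O[Si](CC)(CC)CC)(CC=C(C)C)CC1(SCCCS1)C(=O)c1cc2ccc(OC)cc2oc1=O | intermediate
22 | 7-methoxy-3-({2-[(2R)-2-(3-methylbut-2-en-1-yl)-3-oxo-2-(triethylsilyloxy)butyl]-1,3-dithian-2-yl}carbonyl)-2H-chromen-2-one | CC(=O)[C@@](O[Si](CC)(CC)CC)(CC=C(C)C)CC1(SCCCS1)C(=O)c1cc2ccc(OC)cc2oc1=O | intermediate
23 | lithium aldolate: ring C closed, C2 bearing O–Li and the coumarin, C1 dithiane, C5 triethylsilyl ether (either C2 epimer) | COc1ccc2cc(C3([O-])CC(=O)[C@@](O[Si](CC)(CC)CC)(CC=C(C)C)CC34SCCCS4)c(=O)oc2c1.[Li+] | intermediate (not isolated)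
24 | trifluoroacetate of the aldol (either C2 epimer) | COc1ccc2cc(C3(OC(=O)C(F)(F)F)CC(=O)[C@@](O[Si](CC)(CC)CC)(CC=C(C)C)CC34SCCCS4)c(=O)oc2c1 | intermediate (not isolated)
25 | 7-methoxy-3-[(10R)-10-(3-methylbut-2-en-1-yl)-9-oxo-10-(triethylsilyloxy)-1,5-dithiaspiro[5.5]undec-7-en-7-yl]-2H-chromen-2-one | COc1ccc2cc(C3=CC(=O)[C@@](O[Si](CC)(CC)CC)(CC=C(C)C)CC34SCCCS4)c(=O)oc2c1 | intermediate
26 | 7-methoxy-3-[(4R)-4-(3-methylbut-2-en-1-yl)-3,6-dioxo-4-(triethylsilyloxy)cyclohex-1-en-1-yl]-2H-chromen-2-one | COc1ccc2cc(C3=CC(=O)[C@@](O[Si](CC)(CC)CC)(CC=C(C)C)CC3=O)c(=O)oc2c1 | intermediate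
27 | 3-[(4R)-4-hydroxy-4-(3-methylbut-2-en-1-yl)-3,6-dioxocyclohex-1-en-1-yl]-7-methoxy-2H-chromen-2-one | COc1ccc2cc(C3=CC(=O)[C@@](O)(CC=C(C)C)CC3=O)c(=O)oc2c1 | target

**Totals and risks**

Total step count: 13. Longest linear sequence: 13 steps (from 1 and 2 to 27).

Step 11 (key step). The closure may fail through attack of base on the coumarin lactone, reversal of the aldol addition before the alkoxide is acylated, or migration of the silyl group from the C5 oxygen to the enolate oxygen. The same C2–C3 bond would then be made under Lewis acid control. Ketone 22 would be converted with Me3SiOSO2CF3 and Et3N into the trimethylsilyl enol ether F1. An intramolecular Mukaiyama aldol addition to the C2 ketone (TiCl4, CH2Cl2, −78 °C) would give the β-hydroxy ketone F2. Dehydration of isolated F2 with the Burgess reagent would return to the route at 25.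

Step 12. The oxidant may also attack the prenyl alkene or the electron-rich coumarin, and the silyl ether β to the new C1 ketone may be eliminated under the buffered aqueous conditions. The last two operations would then be exchanged and the unmasking made hydrolytic instead of oxidative. Enone 25 would be desilylated with HF·pyridine to the hydroxy dithiane F3. The dithioketal of F3 would be removed by thiophilic metal-assisted hydrolysis (CuCl2, CuO, aqueous acetone), which comes back to the route at the target 27.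

Step 9. Both silyl ethers may be cleaved, or neither, if the steric difference between them is too small. Both would then be removed on purpose from 20 (HF·pyridine, THF, rt) to give the diol F4. Only the secondary hydroxyl of F4 can be oxidised (Parikh–Doering: SO3·pyridine, DMSO, iPr2NEt), which would give the hydroxy ketone F5. Silylation of the tertiary hydroxyl of F5 (Et3SiOSO2CF3, 2,6-lutidine) would come back to the route at 22.

**Further compounds**

F1 | step 11 | trimethylsilyl enol ether of ketone 22 | C=C(O[Si](C)(C)C)[C@@](O[Si](CC)(CC)CC)(CC=C(C)C)CC1(SCCCS1)C(=O)c1cc2ccc(OC)cc2oc1=O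
F2 | step 11 | β-hydroxy ketone (aldol) with ring C closed, C1 dithiane, C5 triethylsilyl ether (either C2 epimer) | COc1ccc2cc(C3(O)CC(=O)[C@@](O[Si](CC)(CC)CC)(CC=C(C)C)CC34SCCCS4)c(=O)oc2c1
F3 | step 12 | 3-[(10R)-10-hydroxy-10-(3-methylbut-2-en-1-yl)-9-oxo-1,5-dithiaspiro[5.5]undec-7-en-7-yl]-7-methoxy-2H-chromen-2-one | COc1ccc2cc(C3=CC(=O)[C@@](O)(CC=C(C)C)CC34SCCCS4)c(=O)oc2c1
F4 | step 9 | 3-({2-[(2R,3S)-2,3-dihydroxy-2-(3-methylbut-2-en-1-yl)butyl]-1,3-dithian-2-yl}carbonyl)-7-methoxy-2H-chromen-2-one | C[C@H](O)[C@@](O)(CC=C(C)C)CC1(SCCCS1)C(=O)c1cc2ccc(OC)cc2oc1=O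
F5 | step 9 | 3-({2-[(2R)-2-hydroxy-2-(3-methylbut-2-en-1-yl)-3-oxobutyl]-1,3-dithian-2-yl}carbonyl)-7-methoxy-2H-chromen-2-one | CC(=O)[C@@](O)(CC=C(C)C)CC1(SCCCS1)C(=O)c1cc2ccc(OC)cc2oc1=O
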